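Everything rests on cutting two adjacent bonds of ring B at once: the diaryl ether bond O–B2 and the bond from B1 to its carboxyl carbon. Ring B (B1 ester carbon, B2 ether carbon, B4 methoxy carbon, B6 pentanoyl carbon) has oxygen and carbon substituents on the neighbouring atoms B2 and B1, and only B1 lies beside the bulky B6 group. A B1–B2 aryne therefore takes up the protected ring A phenoxide at B2 and carbon dioxide at B1 in one operation. Its precursor is a 2-silylaryl triflate, triflate on B1 and silicon on B2, with the pentanoyl group masked as a dioxolane that also steers the phenoxide.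

Key step: step 7

Remark: ring A is the pentylresorcinol ring and its atoms are named by their substituents (ether carbon, hydroxy carbons, pentyl carbon); the target has no stereocentre; acid 20 is assumed to tolerate a cold work-up at pH 5 and is esterified without storage.

Step 1
Reactants: 1 2-bromo-4-methoxyphenol; 2 pentanoyl chloride
Product: 4 1-(3-bromo-2-hydroxy-5-methoxyphenyl)pentan-1-one, via aryl pentanoate 3 (not isolated)
Conditions: 2 (1.05 equiv), PhCl, 80 °C; then TiCl4 (1.2 equiv), 110 °C; 1 M HCl work-up
Reagents that add atoms: none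
Why: Heating the phenol with the acid chloride should give ester 3, and TiCl4 should then promote a Fries rearrangement in which the acyl group can only move to the free ortho carbon (the para carbon carries the methoxy group, the other ortho carbon bromine), the titanium chelate of the ortho-hydroxy ketone being the driving force and TiCl4 being gentler on the aryl methyl ether than AlCl3.

Step 2
Reactants: 4 1-(3-bromo-2-hydroxy-5-methoxyphenyl)pentan-1-one
Product: 6 [2-bromo-6-(2-butyl-1,3-dioxolan-2-yl)-4-methoxyphenoxy]trimethylsilane, via silyl ether ketone 5 (not isolated)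
Conditions: (Me3Si)2NH, THF, 65 °C, then evaporation; Me3SiOCH2CH2OSiMe3, Me3SiOTf (5 mol %), CH2Cl2, −78 → −20 °C; pyridine, filtration through basic alumina
Reagents that add atoms: hexamethyldisilazane, C[Si](C)(C)N[Si](C)(C)C; 1,2-bis(trimethylsilyloxy)ethane, C[Si](C)(C)OCCO[Si](C)(C)C
Why: Silylation of the chelated phenol removes the hydrogen bond that makes ortho-hydroxyaryl ketones poor substrates for equilibrium ketalisation, and the Noyori ketalisation that follows is driven irreversibly by formation of hexamethyldisiloxane under aprotic conditions, which keep the aryl silyl ether needed for the next step.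

Step 3
Reactants: 6 [2-bromo-6-(2-butyl-1,3-dioxolan-2-yl)-4-methoxyphenoxy]trimethylsilane
Product: 9 2-(2-butyl-1,3-dioxolan-2-yl)-4-methoxy-6-(trimethylsilyl)phenyl trifluoromethanesulfonate, via aryllithium 7 (not isolated), via lithium phenolate 8 (not isolated)
Conditions: n-BuLi, THF, −100 → −78 °C; then Tf2O, −100 → −78 °C; cold aq. NaHCO3
Reagents that add atoms: trifluoromethanesulfonic anhydride, O=S(=O)(OS(=O)(=O)C(F)(F)F)C(F)(F)F
Why: Bromine–lithium exchange should outrun attack at silicon at −100 °C, the aryllithium should undergo the 1,3 oxygen-to-carbon silyl shift (retro-Brook rearrangement) to the phenolate, and Tf2O traps this on oxygen, the dioxolane offering n-BuLi no acidic or electrophilic site.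

Step 4
Reactants: 10 olivetol (5-pentylbenzene-1,3-diol)
Product: 11 1,3-bis(methoxymethoxy)-5-pentylbenzene
Conditions: MOMCl, i-Pr2NEt, CH2Cl2, 0 °C → rt
Reagents that add atoms: chloromethyl methyl ether, COCCl
Why: Base-mediated O-alkylation of both phenols with the reactive α-chloro ether (MOM protection) gives acetals that tolerate organolithiums, hydride, fluoride and carbonate and that fall off together with the dioxolane in the last step.

Step 5
Reactants: 11 1,3-bis(methoxymethoxy)-5-pentylbenzene
Product: 12 1-bromo-2,4-bis(methoxymethoxy)-6-pentylbenzene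
Conditions: NBS (1.0 equiv), MeCN, 0 °C, dark
Reagents that add atoms: N-bromosuccinimide, O=C1CCC(=O)N1Br
Why: Electrophilic aromatic bromination should take place at the ring carbon para to one MOM ether and ortho to the other, next to the pentyl group, because the carbon between the two MOM ethers is the more crowded site, and one equivalent of NBS at 0 °C limits dibromination.

Step 6
Reactants: 12 1-bromo-2,4-bis(methoxymethoxy)-6-pentylbenzene
Product: 15 2,4-bis(methoxymethoxy)-6-pentylphenol, via aryllithium 13 (not isolated), via lithium arylborate 14 (not isolated)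
Conditions: n-BuLi, THF, −78 °C; B(OMe)3, −78 °C → rt; H2O2 (30% aq.), NaOH, 0 °C; aq. NH4Cl under argon
Reagents that add atoms: hydrogen peroxide, OO
Why: Bromine–lithium exchange, borylation of the aryllithium and oxidative 1,2-shift of the aryl group from boron to oxygen (borylation–oxidation) turn C–Br into C–OH at a fixed site, whereas direct lithiation would occur between the two MOM ethers.

Step 7
Reactants: 9 2-(2-butyl-1,3-dioxolan-2-yl)-4-methoxy-6-(trimethylsilyl)phenyl trifluoromethanesulfonate; 15 2,4-bis(methoxymethoxy)-6-pentylphenol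
Product: 20 2-[2,4-bis(methoxymethoxy)-6-pentylphenoxy]-6-(2-butyl-1,3-dioxolan-2-yl)-4-methoxybenzoic acid, via potassium phenolate 16 (not isolated), via aryne 17 (not isolated), via arylpotassium 18 (not isolated), via potassium benzoate 19 (not isolated)
Conditions: 15 (1.5 equiv), KH (1.5 equiv), THF, 0 °C; then KF, 18-crown-6, CO2 (1 atm), slow addition of 9, 0 °C → rt; aq. KH2PO4 (pH 5), 0 °C
Reagents that add atoms: carbon dioxide, O=C=O
Why: Proposed new method: fluoride attacks silicon in 9 and triflate leaves to give aryne 17 across B1–B2, phenolate 16 adds to the in-plane π bond at B2, and the aryl anion 18 left at B1 is carboxylated by CO2 to 19, so the O–B2 bond and the B1–carboxyl bond form in one flask. The closest known reaction types are the three-component coupling of arynes with amines and CO2 to anthranilic acids and the fluoride-induced O-arylation of phenols with 2-silylaryl triflates; a phenolate has not been shown in the first role. No ring is closed and no stereocentre is created. The step needs site selectivity for B2 over B1, which the quaternary dioxolane carbon on B6 should secure by shielding B1 and by stabilising inductively the charge that builds up there, the B4 methoxy group being remote and only weakly opposed. It also needs carboxylation to outrun protonation, for which THF (no acidic C–H), a hydride-derived phenolate (no conjugate acid left in the flask) and a CO2-saturated solution are chosen. Carbonate formation from 16 and CO2 is reversible, and slow addition of 9 keeps the aryne from meeting the product carboxylate.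

Step 8
Reactants: 20 2-[2,4-bis(methoxymethoxy)-6-pentylphenoxy]-6-(2-butyl-1,3-dioxolan-2-yl)-4-methoxybenzoic acid
Product: 22 methyl 2-[2,4-bis(methoxymethoxy)-6-pentylphenoxy]-6-(2-butyl-1,3-dioxolan-2-yl)-4-methoxybenzoate, via caesium benzoate 21 (not isolated)
Conditions: Cs2CO3, MeI, DMF, rt
Reagents that add atoms: iodomethane, CI
Why: Cs2CO3 should convert the acid into the caesium carboxylate 21, whose SN2 alkylation at oxygen by MeI is insensitive to the two ortho substituents that would block a Fischer esterification, and the basic medium leaves the dioxolane and the MOM ethers intact.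

Step 9
Reactants: 22 methyl 2-[2,4-bis(methoxymethoxy)-6-pentylphenoxy]-6-(2-butyl-1,3-dioxolan-2-yl)-4-methoxybenzoate
Product: 23 methyl 2-(2,4-dihydroxy-6-pentylphenoxy)-4-methoxy-6-pentanoylbenzoate (CNP0313056.0)
Conditions: HCl (2 M aq.)–MeOH (1:4), 40 °C
Reagents that add atoms: water, O
Why: Acid-catalysed acetal cleavage should remove the dioxolane by hydrolysis and both MOM ethers by exchange to methanol, which also scavenges the formaldehyde equivalent, while the hindered methyl ester in methanol can only exchange with itself.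

Compound list
1 | 2-bromo-4-methoxyphenol | COc1ccc(O)c(Br)c1 | starting material
2 | pentanoyl chloride | CCCCC(Cl)=O | starting material
3 | 2-bromo-4-methoxyphenyl pentanoate | CCCCC(=O)Oc1ccc(OC)cc1Br | intermediate
4 | 1-(3-bromo-2-hydroxy-5-methoxyphenyl)pentan-1-one | CCCCC(=O)c1cc(OC)cc(Br)c1O | intermediate
5 | 1-[3-bromo-5-methoxy-2-(trimethylsilyloxy)phenyl]pentan-1-one | CCCCC(=O)c1cc(OC)cc(Br)c1O[Si](C)(C)C | intermediate
6 | [2-bromo-6-(2-butyl-1,3-dioxolan-2-yl)-4-methoxyphenoxy]trimethylsilane | CCCCC1(OCCO1)c1cc(OC)cc(Br)c1O[Si](C)(C)C | intermediate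
7 | [3-(2-butyl-1,3-dioxolan-2-yl)-5-methoxy-2-(trimethylsilyloxy)phenyl]lithium | CCCCC1(OCCO1)c1cc(OC)cc([Li])c1O[Si](C)(C)C | intermediate
8 | lithium 2-(2-butyl-1,3-dioxolan-2-yl)-4-methoxy-6-(trimethylsilyl)phenolate | CCCCC1(OCCO1)c1cc(OC)cc([Si](C)(C)C)c1[O-].[Li+] | intermediate
9 | 2-(2-butyl-1,3-dioxolan-2-yl)-4-methoxy-6-(trimethylsilyl)phenyl trifluoromethanesulfonate | CCCCC1(OCCO1)c1cc(OC)cc([Si](C)(C)C)c1OS(=O)(=O)C(F)(F)F | intermediate
10 | olivetol (5-pentylbenzene-1,3-diol) | CCCCCc1cc(O)cc(O)c1 | starting material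
11 | 1,3-bis(methoxymethoxy)-5-pentylbenzene | CCCCCc1cc(OCOC)cc(OCOC)c1 | intermediate
12 | 1-bromo-2,4-bis(methoxymethoxy)-6-pentylbenzene | CCCCCc1cc(OCOC)cc(OCOC)c1Br | intermediate
13 | [2,4-bis(methoxymethoxy)-6-pentylphenyl]lithium | CCCCCc1cc(OCOC)cc(OCOC)c1[Li] | intermediate
14 | lithium [2,4-bis(methoxymethoxy)-6-pentylphenyl]trimethoxyborate | CCCCCc1cc(OCOC)cc(OCOC)c1[B-](OC)(OC)OC.[Li+] | intermediate
15 | 2,4-bis(methoxymethoxy)-6-pentylphenol | CCCCCc1cc(OCOC)cc(OCOC)c1O | intermediate
16 | potassium 2,4-bis(methoxymethoxy)-6-pentylphenolate | CCCCCc1cc(OCOC)cc(OCOC)c1[O-].[K+] | intermediate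
17 | 3-(2-butyl-1,3-dioxolan-2-yl)-5-methoxybenzyne (triple bond across B1–B2) | CCCCC1(OCCO1)C1=CC(OC)=CC#C1 | intermediate
18 | [2-[2,4-bis(methoxymethoxy)-6-pentylphenoxy]-6-(2-butyl-1,3-dioxolan-2-yl)-4-methoxyphenyl]potassium | [K]c1c(Oc2c(CCCCC)cc(OCOC)cc2OCOC)cc(OC)cc1C1(CCCC)OCCO1 | intermediate
19 | potassium 2-[2,4-bis(methoxymethoxy)-6-pentylphenoxy]-6-(2-butyl-1,3-dioxolan-2-yl)-4-methoxybenzoate | [K+].[O-]C(=O)c1c(Oc2c(CCCCC)cc(OCOC)cc2OCOC)cc(OC)cc1C1(CCCC)OCCO1 | intermediate
20 | 2-[2,4-bis(methoxymethoxy)-6-pentylphenoxy]-6-(2-butyl-1,3-dioxolan-2-yl)-4-methoxybenzoic acid | OC(=O)c1c(Oc2c(CCCCC)cc(OCOC)cc2OCOC)cc(OC)cc1C1(CCCC)OCCO1 | intermediate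
21 | caesium 2-[2,4-bis(methoxymethoxy)-6-pentylphenoxy]-6-(2-butyl-1,3-dioxolan-2-yl)-4-methoxybenzoate | [Cs+].[O-]C(=O)c1c(Oc2c(CCCCC)cc(OCOC)cc2OCOC)cc(OC)cc1C1(CCCC)OCCO1 | intermediate
22 | methyl 2-[2,4-bis(methoxymethoxy)-6-pentylphenoxy]-6-(2-butyl-1,3-dioxolan-2-yl)-4-methoxybenzoate | COC(=O)c1c(Oc2c(CCCCC)cc(OCOC)cc2OCOC)cc(OC)cc1C1(CCCC)OCCO1 | intermediate
23 | methyl 2-(2,4-dihydroxy-6-pentylphenoxy)-4-methoxy-6-pentanoylbenzoate | CCCCCc1cc(O)cc(O)c1Oc1cc(OC)cc(C(=O)CCCC)c1C(=O)OC | target

Total step count: 9.
Longest linear sequence: 6 steps (steps 1, 2, 3, 7, 8, 9, or equally steps 4, 5, 6, 7, 8, 9).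

Steps most likely to fail

Step 7 (Proposed new method). The aryl anion may be protonated before it is carboxylated, the phenolate may be held back as its carbonate, or it may add to the wrong aryne carbon. The fallback uses known chemistry, sets out from 6 and 15, and comes back at 22. Methanolysis of the silyl ether of 6 (K2CO3, MeOH) would give 2-bromo-6-(2-butyl-1,3-dioxolan-2-yl)-4-methoxyphenol F1. Triflation (Tf2O, pyridine, CH2Cl2, 0 °C) would give 2-bromo-6-(2-butyl-1,3-dioxolan-2-yl)-4-methoxyphenyl trifluoromethanesulfonate F2. An Ullmann ether synthesis with 15 (CuI, picolinic acid, K3PO4, DMSO, 90 °C), in which copper engages the C–Br bond and leaves the aryl triflate alone, would form the O–B2 bond. Its product is 2-[2,4-bis(methoxymethoxy)-6-pentylphenoxy]-6-(2-butyl-1,3-dioxolan-2-yl)-4-methoxyphenyl trifluoromethanesulfonate F3. Palladium-catalysed methoxycarbonylation of the triflate (Pd(OAc)2, 1,3-bis(diphenylphosphino)propane, CO 1 atm, MeOH, Et3N, DMF, 70 °C) would then form the B1–carboxyl bond and give 22.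

Step 2. Ketal formation at the hindered, electron-rich aryl ketone may stall, or the labile aryl trimethylsilyl ether may be lost on isolation. The fallback separates phenol protection from ketalisation, sets out from 4, and comes back at 6. Silylation with t-BuMe2SiOTf and 2,6-lutidine (CH2Cl2, 0 °C) would give 1-[3-bromo-2-(tert-butyldimethylsilyloxy)-5-methoxyphenyl]pentan-1-one F4. The robust silyl ether allows a classical acid-catalysed ketalisation with chemical removal of water (ethylene glycol, HC(OEt)3, TsOH cat., 40 °C), giving [2-bromo-6-(2-butyl-1,3-dioxolan-2-yl)-4-methoxyphenoxy](tert-butyl)dimethylsilane F5. Bu4NF in THF at 0 °C would free 2-bromo-6-(2-butyl-1,3-dioxolan-2-yl)-4-methoxyphenol F1, and hexamethyldisilazane (THF, 65 °C) would convert this into 6.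

Step 9. The unmasked ketone may assist loss of the methyl ester (hydrolysis to the lactol or isomerisation to the cyclic pseudo-ester), and released formaldehyde may alkylate the electron-rich ring A. The fallback changes the order so that the ester is made last under nearly neutral conditions; it sets out from 20 and comes back at 23. Aqueous acid (2 M HCl, THF, 40 °C, with 1,3-dimethoxybenzene as formaldehyde scavenger) would remove the dioxolane and both MOM groups from 20. This gives 2-(2,4-dihydroxy-6-pentylphenoxy)-4-methoxy-6-pentanoylbenzoic acid F6, expected to be in equilibrium with its hydroxyphthalide lactol. Alkylation of the open carboxylate with MeI and KHCO3 in DMF at rt, a base too weak to deprotonate the phenols, should then give 23.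

Further compounds
F1 | step 7 | 2-bromo-6-(2-butyl-1,3-dioxolan-2-yl)-4-methoxyphenol | CCCCC1(OCCO1)c1cc(OC)cc(Br)c1O
F2 | step 7 | 2-bromo-6-(2-butyl-1,3-dioxolan-2-yl)-4-methoxyphenyl trifluoromethanesulfonate | CCCCC1(OCCO1)c1cc(OC)cc(Br)c1OS(=O)(=O)C(F)(F)F
F3 | step 7 | 2-[2,4-bis(methoxymethoxy)-6-pentylphenoxy]-6-(2-butyl-1,3-dioxolan-2-yl)-4-methoxyphenyl trifluoromethanesulfonate | CCCCC1(OCCO1)c1cc(OC)cc(Oc2c(CCCCC)cc(OCOC)cc2OCOC)c1OS(=O)(=O)C(F)(F)F
F4 | step 2 | 1-[3-bromo-2-(tert-butyldimethylsilyloxy)-5-methoxyphenyl]pentan-1-one | CCCCC(=O)c1cc(OC)cc(Br)c1O[Si](C)(C)C(C)(C)C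
F5 | step 2 | [2-bromo-6-(2-butyl-1,3-dioxolan-2-yl)-4-methoxyphenoxy](tert-butyl)dimethylsilane | CCCCC1(OCCO1)c1cc(OC)cc(Br)c1O[Si](C)(C)C(C)(C)C
F6 | step 9 | 2-(2,4-dihydroxy-6-pentylphenoxy)-4-methoxy-6-pentanoylbenzoic acid | CCCCCc1cc(O)cc(O)c1Oc1cc(OC)cc(C(=O)CCCC)c1C(O)=O
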